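Amounts first: this flask holds twice as much nucleophile as electrophile, and less free base than either.

electrophile 0.010 M; nucleophile 0.0200 M; free base 3.00 mM; time 25 s

    electrophile + nucleophile → acid set free + target (k1 = 0.84 M⁻¹ s⁻¹)
    nucleophile + acid set free ⇌ protonated nucleophile, settled at all times (K2 = 37000 M⁻¹)
    acid set free + free base ⇌ salt of the base, settled at all times (K3 = 590 M⁻¹)
    crystals ⇌ acid set free, rate k4*(cs4 - [acid set free]) while solid is left; crystals form when [acid set free] > cs4 (cs4 = 3.2 mM, k4 = 0.53 s⁻¹)
    free base + target → over-reaction product (k5 = 7.9 M⁻¹ s⁻¹)

- part of the electrophile that has reacted at 25 s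
- share of the unused nucleophile that is free and not bound as protonated nucleophile, at 25 s

- what is said of acid set free includes crystals
- crystals is a solid; its amount is given per volume of the solution
- run time (flask): 25 s

The rule of thumb I use at the bench is that each turnover costs two nucleophiles, one that reacts and one that catches the acid set free. With this charge, free nucleophile then stays at twice the electrophile, and the fraction x of electrophile reacted follows a second-order curve. Its clock is the two-for-one lifetime τ, the time in which x reaches one half. I count how many such lifetimes N have passed:

τ = 1 / (2 × 0.84 M⁻¹ s⁻¹ × 0.010 M) = 59.5 s

N = 25 s / τ = 0.420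

x = N / (1 + N) = 29.6 %

free share = 2(1 − x) / (2 − x) = 82.6 %

The rule stops working where the free base begins to win the acid. At the charge, the nucleophile's binding strength is 740 against 1.8 for the base, so the border lies at a free nucleophile fraction of 0.239 % of its charge. My reckoning leaves 70.4 % free, so protonated nucleophile stays the resting state of the acid.

The forecast reckons the same way, its grounds being that “each reaction event uses up two nucleophiles”. It gives 29.6 % (29.2 % to 30 %) and 82.7 % (82 % to 83.4 %), so my share stands level with its own.

The flask gives 29.6 % and 82.7 %.

The main reason that this flask stands at 29.6 % is the moment of the reading, 25 s and not ten times later: the same flask left that long stands at 80.9 %. At 250 s the count is 4.20 lifetimes, so the rule gives 80.8 %. In the neighbour flask with 0.0050 M of nucleophile, the limiting reagent, the same τ serves as the lifetime of a pseudo-first-order decay of the nucleophile, so exp(−N) gives 65.7 %, and that flask holds 67 % of its nucleophile free at 25.0 s.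

The numbers belong to no real substance; no experiment stands behind them.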